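**Early times.** Early on, we take it, substrate goes two ways: alone into single ring, at a rate that follows [substrate], and in pairs towards open dimer and open trimer, at a rate that follows [substrate] squared. If so, your hunch holds that a stronger charge costs ring, and the quick number you want is how much.

| flask | substrate | remark | time |
|---|---|---|---|
| Sunday's | 1.3 M | run made earlier |  |
| cedar | 1.0 M |  | 8.0 h |
| larch | 1.5 M |  | 8.0 h |
| elm | 2.5 M |  | 8.0 h |

Sunday's run (percent of the substrate charged)

| time / h | single ring / % | open dimer / % | open trimer / % |
|---|---|---|---|
| 0.333 | 2 | 8 | 0 |
| 0.667 | 8 | 19 | 0 |
| 1.50 | 11 | 33 | 6 |
| 4.00 | 16 | 38 | 11 |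

(each reading ± 2 percentage points)

- percent here means substrate units held: one open dimer or ring dimer counts as two
- percent here means substrate units held: one open trimer counts as three
- the numbers in the tables scatter by 2 percentage points (one standard deviation)
- "hardly changes" means that all values lie within two and a half points (for a concentration: within two and a half percent of the largest)

- share of single ring in all that became single ring or open dimer or open trimer or ring dimer for cedar, larch, elm, in this order
- the shape of the row from first to last (falls all the way / falls, then rises / rises all the way / hardly changes / rises, then falls)

**One concentration.** Sunday's first ring reading is 2 % against a scatter of 2 percentage points, so we read Sunday's run at 4.00 h instead. There it shows single ring at 16 % and open dimer plus open trimer at 49.0 %. Counting the unread remainder as substrate leaves 0.455 M, and the logarithmic mean of that and the charge is 0.805 M. Multiplying this mean by ring over the rest gives 0.263 M, the crossover concentration, the [substrate] at which both ways take substrate equally fast. The ring share (the selectivity) over a stretch is then this value divided by itself plus the mean [substrate].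

**Our reckoning.** In Sunday's run ring is the smaller stream, so we treat it as a correction to the pairing. Substrate then falls at k[substrate]([substrate] + crossover), and Sunday's loss gives k = 0.259 L mol⁻¹ h⁻¹. At 8.0 h this leaves 0.224 M in cedar, 0.257 M in larch and 0.291 M in elm. The shares come to 33.6 %, 27.2 % and 20.4 %, so the row falls all the way.

**The forecast.** The forecast, close to ours but not identical, reads 33 %, 27 % and 20 %, a row that falls all the way, on the ground that “More concentrated runs favour oligomers, so the share falls throughout”.

**The result.** The flasks give 33.0 %, 26.0 % and 18.6 %, and the row falls all the way. Elm holds 0.0116 % of decomposition product at 8.00 h, and that step moves elm's share by nothing.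

    substrate + open dimer → open trimer (k = 0.120 L mol⁻¹ h⁻¹)
    2 substrate → open dimer (k = 0.160 L mol⁻¹ h⁻¹)
    substrate → single ring (k = 0.0890 h⁻¹)
    substrate → decomposition product (k = 5.90 × 10⁻⁵ h⁻¹)
    open dimer → ring dimer (k = 0.0190 h⁻¹)

Now larch at 4.00 h: substrate stands at 24.5 %, so the mean [substrate] is 0.805 M, and 0.263 M gives a ring share of 24.6 %. The larch flask at that time has a ring share of 22.9 %.

The runs are simulated for substances that don't exist; noise was put on by code.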